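**Plan**
- Retrosynthesis removes the two isovalerates and the C3 inversion, cuts C13–C16 and C11–C12 of the side chain, then C8–C9 and C5–C10 together, and last C6–C7 and C3–C4 of the open chain.
- The double cut is possible because in ring B the bonds C5–C10 and C8–C9 flank the C6 oxygen (a carbonyl retron) and C11 on C9 can be an ester: ring B is the adduct of a C5–C8 oxido-diene centred on C6 and a C9=C10 enoate, with C1–C4 of ring A as the tether.
- Forward: methyl geranate supplies C1, C2, C9–C11 and C20, isoprene monoxide C4–C6, C18 and C19, propenyllithium C7, C8 and C17. One base treatment closes ring A and then ring B; the C12–C16 chain and the ester pattern follow.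
- Stereochemistry: C3 and C4 come from an iridium-catalysed anti tert-(hydroxy)prenylation, and C5 and C10 are relayed from them in the cascade. C6 is set by α-face hydride delivery, C3 is inverted by oxidation and bulky-hydride reduction, and 13E comes from a Z enol phosphate and a cuprate.

Key step: step 8

Numbering: labdane numbers are used throughout (ring A = C1–C5, C10; ring B = C5–C10; C17 on C8; C18 α and C19 β on C4; C20 on C10; C11 on C9). TBS = tert-butyldimethylsilyl.

Assumption: the (R)-Tol-BINAP iridium catalyst is taken to give the (6S,7S) diol 4; if the sense of induction is the reverse, the (S) ligand is used and nothing else changes.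

**Route**

Step 1
Reactants: 1 methyl (2E)-3,7-dimethylocta-2,6-dienoate (methyl geranate)
Product: 2 methyl (2E)-3-methyl-6-oxohex-2-enoate
Conditions: O3 (1 equiv), CH2Cl2–MeOH, −78 °C; then Me2S, −78 °C → rt
Reagents that add atoms: ozone, [O-][O+]=O
Why: Ozonolysis, in which the electron-rich trisubstituted C6–C7 alkene reacts far faster with electrophilic ozone than the ester-conjugated C2–C3 alkene, so one equivalent should cleave only the isopropylidene end.

Step 2
Reactants: 2 methyl (2E)-3-methyl-6-oxohex-2-enoate; 3 2-methyl-2-vinyloxirane (isoprene monoxide, racemic)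
Product: 4 methyl (2E,6S,7S)-6-hydroxy-7-(hydroxymethyl)-3,7-dimethylnona-2,8-dienoate
Conditions: 3 (3 equiv), i-PrOH (2 equiv), Ir(η3-allyl)[(R)-Tol-BINAP](κ2-C,O-4-cyano-3-nitrobenzoate) (5 mol%), K3PO4 (5 mol%), THF, 60 °C
Reagents that add atoms: isoprene monoxide (3), CC1(C=C)CO1
Why: Iridium-catalysed transfer-hydrogenative carbonyl tert-(hydroxy)prenylation, in which the (E)-σ-allyliridium species from the vinyl epoxide adds through a closed chair transition state, setting quaternary C4 anti to the C3 hydroxyl, while the Tol-BINAP ligand selects the aldehyde face (3S).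

Step 3
Reactants: 4 methyl (2E,6S,7S)-6-hydroxy-7-(hydroxymethyl)-3,7-dimethylnona-2,8-dienoate
Product: 5 methyl (2E,6S,7S)-6-(TBSO)-7-[(TBSO)methyl]-3,7-dimethylnona-2,8-dienoate
Conditions: TBSOTf (2.5 equiv), 2,6-lutidine, CH2Cl2, −78 → 0 °C
Reagents that add atoms: tert-butyldimethylsilyl triflate, CC(C)(C)[Si](C)(C)OS(=O)(=O)C(F)(F)F
Why: Silyl ether formation with the silyl triflate, which is reactive enough for the secondary C3 hydroxyl beside quaternary C4 as well as for the primary one.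

Step 4
Reactants: 5 methyl (2E,6S,7S)-6-(TBSO)-7-[(TBSO)methyl]-3,7-dimethylnona-2,8-dienoate
Product: 7 methyl (2E,6S,7S)-6-(TBSO)-7-[(TBSO)methyl]-9-hydroxy-3,7-dimethylnon-2-enoate, via B-alkyl-9-BBN adduct 6 (not isolated)
Conditions: 9-BBN (2 equiv), THF, 0 → 50 °C; then NaBO3·4H2O, H2O, rt
Reagents that add atoms: sodium perborate, [Na+].[Na+].O[B-]1(O)OO[B-](O)(O)OO1
Why: Brown hydroboration–oxidation, in which 9-BBN adds to the monosubstituted vinyl group at its terminal carbon and ignores the trisubstituted ester-conjugated alkene, and perborate oxidises the C–B bond without harming the methyl ester.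

Step 5
Reactants: 7 methyl (2E,6S,7S)-6-(TBSO)-7-[(TBSO)methyl]-9-hydroxy-3,7-dimethylnon-2-enoate
Product: 8 methyl (2E,6S,7S)-6-(TBSO)-7-[(TBSO)methyl]-3,7-dimethyl-9-oxonon-2-enoate
Conditions: Dess–Martin periodinane, NaHCO3, CH2Cl2, 0 °C → rt
Reagents that add atoms: none
Why: Dess–Martin oxidation of a primary alcohol to the aldehyde under buffered conditions that leave silyl ethers and the enoate alone.

Step 6
Reactants: 8 methyl (2E,6S,7S)-6-(TBSO)-7-[(TBSO)methyl]-3,7-dimethyl-9-oxonon-2-enoate; 9 (E)-1-bromoprop-1-ene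
Product: 10 methyl (2E,6S,7S,10E)-6-(TBSO)-7-[(TBSO)methyl]-9-hydroxy-3,7-dimethyldodeca-2,10-dienoate (both C9 epimers)
Conditions: 9 (1.5 equiv), t-BuLi (3 equiv), Et2O, −78 °C; then 8, −78 °C; H2O
Reagents that add atoms: (E)-1-bromoprop-1-ene (9), C/C=C/Br
Why: Bromine–lithium exchange with retention of alkene geometry followed by 1,2-addition of the alkenyllithium to the aldehyde, which at −78 °C is much faster than attack on the β,β-disubstituted enoate; the new carbinol centre is uncontrolled and is removed in step 7.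

Step 7
Reactants: 10 methyl (2E,6S,7S,10E)-6-(TBSO)-7-[(TBSO)methyl]-9-hydroxy-3,7-dimethyldodeca-2,10-dienoate
Product: 11 methyl (2E,6S,7S,10E)-6-(TBSO)-7-[(TBSO)methyl]-3,7-dimethyl-9-oxododeca-2,10-dienoate
Conditions: Dess–Martin periodinane, NaHCO3, CH2Cl2, 0 °C → rt
Reagents that add atoms: none
Why: Dess–Martin oxidation of the allylic alcohol to the (E)-propenyl ketone, which converges both carbinol epimers.

Step 8
Reactants: 11 methyl (2E,6S,7S,10E)-6-(TBSO)-7-[(TBSO)methyl]-3,7-dimethyl-9-oxododeca-2,10-dienoate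
Product: 15 methyl 3β,19-bis(TBSO)-6-oxo-12,13,14,15,16-pentanorlabdan-11-oate (5α-H; 8β-CH3; 9β-CO2Me; 10β-CH3), via lithium dienolate 12 (not isolated), via ring A ester enolate 13 (not isolated), via C6 lithium enolate 14 (not isolated)
Conditions: LiN(SiMe3)2 (1.2 equiv), THF, −78 °C → rt; AcOH, −78 °C
Reagents that add atoms: none
Why: The amide base removes a C5 proton to give the cross-conjugated Z(O)-dienolate 12, whose C5 adds to C10 of the enoate; the C9 ester enolate 13 then adds to C8 of the propenyl ketone and leaves the C6 enolate 14, which is protonated on quench. The closest known reaction type is the lithium amide promoted intramolecular double Michael addition (a stepwise anionic [4+2] cycloaddition) of an oxido-diene tethered to an enoate, known to give fused bicycles; a fully substituted acceptor carbon beside quaternary C4 is a harder substrate for the same reaction. Ring A closes by 6-exo-trig addition (C5–C10) and ring B by 6-endo-trig addition (C9–C8). C5 and C10 are set by a chair-like C1–C4 tether with the C3 silyl ether equatorial and the C19 arm axial, and with lithium bridging the dienolate oxygen and the ester carbonyl so that the ester lies endo and the tether exo, which should give 5α-H and 10β-CH3; the E enoate places the ester cis to C20 (9β) and the E propenyl group gives 8β-CH3, two centres that are erased in steps 9 and 10. The step needs deprotonation at C5 rather than at the propenyl methyl and addition to one enoate face: the first is secured by the hindered amide at low temperature and by reversible proton transfer from the unproductive enolate, the second by the equatorial preference of the C3 OTBS group and the Z(O) geometry that the bulk of C4 enforces.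

Step 9
Reactants: 15 methyl 3β,19-bis(TBSO)-6-oxo-12,13,14,15,16-pentanorlabdan-11-oate
Product: 17 methyl 3β,19-bis(TBSO)-6-oxo-12,13,14,15,16-pentanorlabd-7-en-11-oate (9β-CO2Me), via trimethylsilyl enol ether 16 (not isolated)
Conditions: LiN(i-Pr)2, Me3SiCl, THF, −78 °C; then Pd(OAc)2 (1.1 equiv), MeCN, rt
Reagents that add atoms: none
Why: Saegusa–Ito oxidation, in which kinetic enolisation occurs at the C7 methylene (C5 is a hindered methine) and syn β-hydride elimination of H8 from the palladium enolate gives the 7-en-6-one.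

Step 10
Reactants: 17 methyl 3β,19-bis(TBSO)-6-oxo-12,13,14,15,16-pentanorlabd-7-en-11-oate
Product: 19 methyl 3β,19-bis(TBSO)-6-oxo-12,13,14,15,16-pentanorlabd-8-en-11-oate, via extended lithium enolate 18 (not isolated)
Conditions: LiN(i-Pr)2 (1.1 equiv), THF, −78 → 0 °C; recool to −78 °C, AcOH (excess); cold work-up, used crude
Reagents that add atoms: none
Why: Deconjugative kinetic protonation of an extended enolate: the C9–H (γ to the enone, α to the ester) is removed and the delocalised anion is protonated at C7 next to the ketone, as in the deconjugation of 4-en-3-ones and the C3 alkylation of Hagemann's ester, which places the alkene at C8–C9 in conjugation with the ester.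

Step 11
Reactants: 19 methyl 3β,19-bis(TBSO)-6-oxo-12,13,14,15,16-pentanorlabd-8-en-11-oate
Product: 20 3β,19-bis(TBSO)-12,13,14,15,16-pentanorlabd-8-ene-6β,11-diol
Conditions: i-Bu2AlH (5 equiv), CH2Cl2, −78 → −20 °C; aq. potassium sodium tartrate
Reagents that add atoms: none
Why: Aluminium hydride reduction, in which the enoate gives the allylic alcohol by 1,2-reduction and the C6 ketone is attacked from the α face because the β face is shielded by the axial C19 and C20 groups, which sets 6β-OH (6R).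

Step 12
Reactants: 20 3β,19-bis(TBSO)-12,13,14,15,16-pentanorlabd-8-ene-6β,11-diol
Product: 21 11-bromo-3β,19-bis(TBSO)-12,13,14,15,16-pentanorlabd-8-en-6β-ol
Conditions: CBr4, PPh3, 2,6-lutidine, CH2Cl2, −20 °C; used crude
Reagents that add atoms: carbon tetrabromide, BrC(Br)(Br)Br
Why: Appel reaction, which converts the primary allylic hydroxyl into the bromide while the 6β-hydroxyl, syn-axial to C19 and C20, is too hindered to react and cannot cyclise onto C11 without a bridgehead alkene.

Step 13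
Reactants: 21 11-bromo-3β,19-bis(TBSO)-12,13,14,15,16-pentanorlabd-8-en-6β-ol; 22 tert-butyl 3-oxobutanoate (tert-butyl acetoacetate)
Product: 23 tert-butyl 3β,19-bis(TBSO)-6β-hydroxy-13-oxo-16-norlabd-8-en-15-oate
Conditions: 22 (3 equiv), NaH then n-BuLi, THF, 0 °C; then 21, 0 °C; AcOH
Reagents that add atoms: tert-butyl acetoacetate (22), CC(=O)CC(=O)OC(C)(C)C
Why: γ-Alkylation of the acetoacetate dianion, whose terminal carbanion displaces the primary allylic bromide by SN2 to form C11–C12, with one extra equivalent of dianion consumed by the free hydroxyl.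

Step 14
Reactants: 23 tert-butyl 3β,19-bis(TBSO)-6β-hydroxy-13-oxo-16-norlabd-8-en-15-oate
Product: 24 tert-butyl (13Z)-13-(diethoxyphosphoryloxy)-3β,19-bis(TBSO)-6β-hydroxy-16-norlabda-8,13-dien-15-oate
Conditions: NaH (1.05 equiv), Et2O, 0 °C; ClP(O)(OEt)2, 0 °C → rt
Reagents that add atoms: diethyl chlorophosphate, CCOP(=O)(Cl)OCC
Why: O-Phosphorylation of the sodium enolate of the β-keto ester, whose chelated geometry is carried into the Z enol phosphate; one equivalent of base deprotonates only the far more acidic keto ester.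

Step 15
Reactants: 24 tert-butyl (13Z)-13-(diethoxyphosphoryloxy)-3β,19-bis(TBSO)-6β-hydroxy-16-norlabda-8,13-dien-15-oate
Product: 25 tert-butyl (13E)-3β,19-bis(TBSO)-6β-hydroxylabda-8,13-dien-15-oate
Conditions: Me2CuLi (from CuI and MeLi, 4 equiv), Et2O, −78 → −40 °C; aq. NH4Cl
Reagents that add atoms: lithium dimethylcuprate (from MeLi and CuI), [Li+].C[Cu-]C
Why: Addition–elimination of the organocuprate on the enol phosphate with retention of geometry, which delivers the C16 methyl cis to the ester and hence the 13E trisubstituted enoate.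

Step 16
Reactants: 25 tert-butyl (13E)-3β,19-bis(TBSO)-6β-hydroxylabda-8,13-dien-15-oate
Product: 26 tert-butyl (13E)-3β,6β,19-trihydroxylabda-8,13-dien-15-oate
Conditions: Bu4NF, THF, 50 °C
Reagents that add atoms: none
Why: Fluoride-induced cleavage of both silyl ethers, to which the tert-butyl ester and both alkenes are inert.

Step 17
Reactants: 26 tert-butyl (13E)-3β,6β,19-trihydroxylabda-8,13-dien-15-oate; 27 3-methylbutanoyl chloride
Product: 28 tert-butyl (13E)-3β,6β-dihydroxy-19-(3-methylbutanoyloxy)labda-8,13-dien-15-oate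
Conditions: 27 (1.05 equiv), 2,4,6-collidine, CH2Cl2, −40 → 0 °C
Reagents that add atoms: 3-methylbutanoyl chloride (27), CC(C)CC(=O)Cl
Why: Selective acylation of the primary C19 hydroxyl with one equivalent of acid chloride at low temperature, since both secondary hydroxyls sit beside fully substituted carbons.

Step 18
Reactants: 28 tert-butyl (13E)-3β,6β-dihydroxy-19-(3-methylbutanoyloxy)labda-8,13-dien-15-oate
Product: 29 tert-butyl (13E)-19-(3-methylbutanoyloxy)-3,6-dioxolabda-8,13-dien-15-oate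
Conditions: Dess–Martin periodinane (3 equiv), NaHCO3, CH2Cl2, 0 °C → rt; used crude
Reagents that add atoms: none
Why: Dess–Martin oxidation of both secondary alcohols to the 3,6-dione under buffered conditions that should not move the C8–C9 alkene.

Step 19
Reactants: 29 tert-butyl (13E)-19-(3-methylbutanoyloxy)-3,6-dioxolabda-8,13-dien-15-oate
Product: 30 tert-butyl (13E)-3α,6β-dihydroxy-19-(3-methylbutanoyloxy)labda-8,13-dien-15-oate
Conditions: LiBH(s-Bu)3 (3 equiv), THF, −78 → −40 °C; H2O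
Reagents that add atoms: none
Why: Bulky trialkylborohydride reduction, which attacks the C3 carbonyl along the equatorial trajectory to give the axial 3α alcohol (3R), as with 4,4-disubstituted 3-oxo terpenoids, and reaches C6 only from the α face, restoring 6β-OH (6R).

Step 20
Reactants: 30 tert-butyl (13E)-3α,6β-dihydroxy-19-(3-methylbutanoyloxy)labda-8,13-dien-15-oate; 31 3-methylbutanoic anhydride
Product: 32 tert-butyl (13E)-6β-hydroxy-3α,19-bis(3-methylbutanoyloxy)labda-8,13-dien-15-oate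
Conditions: 31 (3 equiv), DMAP, Et3N, CH2Cl2, rt
Reagents that add atoms: 3-methylbutanoic anhydride (31), CC(C)CC(=O)OC(=O)CC(C)C
Why: DMAP-catalysed acylation, which should esterify the axial 3α hydroxyl while the 6β hydroxyl, syn-axial to both C19 and C20, stays free.

Step 21
Reactants: 32 tert-butyl (13E)-6β-hydroxy-3α,19-bis(3-methylbutanoyloxy)labda-8,13-dien-15-oate
Product: 33 (13E)-6β-hydroxy-3α,19-bis(3-methylbutanoyloxy)labda-8,13-dien-15-oic acid (CNP0333611.1)
Conditions: CF3CO2H, CH2Cl2, 0 °C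
Reagents that add atoms: none
Why: Acidolysis of the tert-butyl ester by loss of isobutene, which should leave the two isovalerates, the hindered alcohol and the tetrasubstituted alkene unchanged.

**Compound list**

1 | methyl (2E)-3,7-dimethylocta-2,6-dienoate (methyl geranate) | CC(C)=CCC/C(C)=C/C(=O)OC | starting material
2 | methyl (2E)-3-methyl-6-oxohex-2-enoate | O=CCC/C(C)=C/C(=O)OC | intermediate
3 | 2-methyl-2-vinyloxirane (isoprene monoxide, racemic) | CC1(C=C)CO1 | starting material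
4 | methyl (2E,6S,7S)-6-hydroxy-7-(hydroxymethyl)-3,7-dimethylnona-2,8-dienoate | C=C[C@@](C)(CO)[C@@H](O)CC/C(C)=C/C(=O)OC | intermediate
5 | methyl (2E,6S,7S)-6-(TBSO)-7-[(TBSO)methyl]-3,7-dimethylnona-2,8-dienoate | C=C[C@@](C)(CO[Si](C)(C)C(C)(C)C)[C@@H](O[Si](C)(C)C(C)(C)C)CC/C(C)=C/C(=O)OC | intermediate
6 | B-alkyl-9-BBN adduct of 5 (boron on the terminal chain carbon) | C(C[C@@](C)(CO[Si](C)(C)C(C)(C)C)[C@@H](O[Si](C)(C)C(C)(C)C)CC/C(C)=C/C(=O)OC)B1C2CCCC1CCC2 | intermediate
7 | methyl (2E,6S,7S)-6-(TBSO)-7-[(TBSO)methyl]-9-hydroxy-3,7-dimethylnon-2-enoate | OCC[C@@](C)(CO[Si](C)(C)C(C)(C)C)[C@@H](O[Si](C)(C)C(C)(C)C)CC/C(C)=C/C(=O)OC | intermediate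
8 | methyl (2E,6S,7S)-6-(TBSO)-7-[(TBSO)methyl]-3,7-dimethyl-9-oxonon-2-enoate | O=CC[C@@](C)(CO[Si](C)(C)C(C)(C)C)[C@@H](O[Si](C)(C)C(C)(C)C)CC/C(C)=C/C(=O)OC | intermediate
9 | (E)-1-bromoprop-1-ene | C/C=C/Br | starting material
10 | methyl (2E,6S,7S,10E)-6-(TBSO)-7-[(TBSO)methyl]-9-hydroxy-3,7-dimethyldodeca-2,10-dienoate (both C9 epimers) | C/C=C/C(O)C[C@@](C)(CO[Si](C)(C)C(C)(C)C)[C@@H](O[Si](C)(C)C(C)(C)C)CC/C(C)=C/C(=O)OC | intermediate
11 | methyl (2E,6S,7S,10E)-6-(TBSO)-7-[(TBSO)methyl]-3,7-dimethyl-9-oxododeca-2,10-dienoate (cascade precursor) | C/C=C/C(=O)C[C@@](C)(CO[Si](C)(C)C(C)(C)C)[C@@H](O[Si](C)(C)C(C)(C)C)CC/C(C)=C/C(=O)OC | intermediate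
12 | lithium (2E,8Z,10E) cross-conjugated dienolate of 11 (C5=C6–OLi) | C/C=C/C(O[Li])=C/[C@@](C)(CO[Si](C)(C)C(C)(C)C)[C@@H](O[Si](C)(C)C(C)(C)C)CC/C(C)=C/C(=O)OC | intermediate
13 | ring A Michael adduct as its lithium ester enolate (5α-H; 10β-CH3) | C/C=C/C(=O)[C@H]1[C@@](C)(CO[Si](C)(C)C(C)(C)C)[C@@H](O[Si](C)(C)C(C)(C)C)CC[C@]1(C)C=C(OC)O[Li] | intermediate
14 | lithium C6 enolate of 15 (C6=C7) | C[C@@H]1[C@H](C(=O)OC)[C@@]2(C)CC[C@H](O[Si](C)(C)C(C)(C)C)[C@](C)(CO[Si](C)(C)C(C)(C)C)[C@@H]2C(O[Li])=C1 | intermediate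
15 | methyl 3β,19-bis(TBSO)-6-oxo-12,13,14,15,16-pentanorlabdan-11-oate (5α-H; 8β-CH3; 9β-CO2Me; 10β-CH3) | C[C@@H]1[C@H](C(=O)OC)[C@@]2(C)CC[C@H](O[Si](C)(C)C(C)(C)C)[C@](C)(CO[Si](C)(C)C(C)(C)C)[C@@H]2C(=O)C1 | intermediate
16 | 6-trimethylsilyloxy-6-ene (trimethylsilyl enol ether of 15) | C[C@@H]1[C@H](C(=O)OC)[C@@]2(C)CC[C@H](O[Si](C)(C)C(C)(C)C)[C@](C)(CO[Si](C)(C)C(C)(C)C)[C@@H]2C(O[Si](C)(C)C)=C1 | intermediate
17 | methyl 3β,19-bis(TBSO)-6-oxo-12,13,14,15,16-pentanorlabd-7-en-11-oate (9β-CO2Me) | CC1=CC(=O)[C@H]2[C@@](C)(CO[Si](C)(C)C(C)(C)C)[C@@H](O[Si](C)(C)C(C)(C)C)CC[C@]2(C)[C@H]1C(=O)OC | intermediate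
18 | extended lithium enolate of 17 (6-oxido-6,8-diene) | CC1=C(C(=O)OC)[C@@]2(C)CC[C@H](O[Si](C)(C)C(C)(C)C)[C@](C)(CO[Si](C)(C)C(C)(C)C)[C@@H]2C(O[Li])=C1 | intermediate
19 | methyl 3β,19-bis(TBSO)-6-oxo-12,13,14,15,16-pentanorlabd-8-en-11-oate | CC1=C(C(=O)OC)[C@@]2(C)CC[C@H](O[Si](C)(C)C(C)(C)C)[C@](C)(CO[Si](C)(C)C(C)(C)C)[C@@H]2C(=O)C1 | intermediate
20 | 3β,19-bis(TBSO)-12,13,14,15,16-pentanorlabd-8-ene-6β,11-diol | CC1=C(CO)[C@@]2(C)CC[C@H](O[Si](C)(C)C(C)(C)C)[C@](C)(CO[Si](C)(C)C(C)(C)C)[C@@H]2[C@H](O)C1 | intermediate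
21 | 11-bromo-3β,19-bis(TBSO)-12,13,14,15,16-pentanorlabd-8-en-6β-ol | CC1=C(CBr)[C@@]2(C)CC[C@H](O[Si](C)(C)C(C)(C)C)[C@](C)(CO[Si](C)(C)C(C)(C)C)[C@@H]2[C@H](O)C1 | intermediate
22 | tert-butyl 3-oxobutanoate (tert-butyl acetoacetate) | CC(=O)CC(=O)OC(C)(C)C | starting material
23 | tert-butyl 3β,19-bis(TBSO)-6β-hydroxy-13-oxo-16-norlabd-8-en-15-oate | CC1=C(CCC(=O)CC(=O)OC(C)(C)C)[C@@]2(C)CC[C@H](O[Si](C)(C)C(C)(C)C)[C@](C)(CO[Si](C)(C)C(C)(C)C)[C@@H]2[C@H](O)C1 | intermediate
24 | tert-butyl (13Z)-13-(diethoxyphosphoryloxy)-3β,19-bis(TBSO)-6β-hydroxy-16-norlabda-8,13-dien-15-oate | CC1=C(CC/C(OP(=O)(OCC)OCC)=C/C(=O)OC(C)(C)C)[C@@]2(C)CC[C@H](O[Si](C)(C)C(C)(C)C)[C@](C)(CO[Si](C)(C)C(C)(C)C)[C@@H]2[C@H](O)C1 | intermediate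
25 | tert-butyl (13E)-3β,19-bis(TBSO)-6β-hydroxylabda-8,13-dien-15-oate | CC1=C(CC/C(C)=C/C(=O)OC(C)(C)C)[C@@]2(C)CC[C@H](O[Si](C)(C)C(C)(C)C)[C@](C)(CO[Si](C)(C)C(C)(C)C)[C@@H]2[C@H](O)C1 | intermediate
26 | tert-butyl (13E)-3β,6β,19-trihydroxylabda-8,13-dien-15-oate | CC1=C(CC/C(C)=C/C(=O)OC(C)(C)C)[C@@]2(C)CC[C@H](O)[C@](C)(CO)[C@@H]2[C@H](O)C1 | intermediate
27 | 3-methylbutanoyl chloride (isovaleryl chloride) | CC(C)CC(=O)Cl | starting material
28 | tert-butyl (13E)-3β,6β-dihydroxy-19-(3-methylbutanoyloxy)labda-8,13-dien-15-oate | CC1=C(CC/C(C)=C/C(=O)OC(C)(C)C)[C@@]2(C)CC[C@H](O)[C@](C)(COC(=O)CC(C)C)[C@@H]2[C@H](O)C1 | intermediate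
29 | tert-butyl (13E)-19-(3-methylbutanoyloxy)-3,6-dioxolabda-8,13-dien-15-oate | CC1=C(CC/C(C)=C/C(=O)OC(C)(C)C)[C@@]2(C)CCC(=O)[C@](C)(COC(=O)CC(C)C)[C@@H]2C(=O)C1 | intermediate
30 | tert-butyl (13E)-3α,6β-dihydroxy-19-(3-methylbutanoyloxy)labda-8,13-dien-15-oate | CC1=C(CC/C(C)=C/C(=O)OC(C)(C)C)[C@@]2(C)CC[C@@H](O)[C@](C)(COC(=O)CC(C)C)[C@@H]2[C@H](O)C1 | intermediate
31 | 3-methylbutanoic anhydride (isovaleric anhydride) | CC(C)CC(=O)OC(=O)CC(C)C | starting material
32 | tert-butyl (13E)-6β-hydroxy-3α,19-bis(3-methylbutanoyloxy)labda-8,13-dien-15-oate | CC1=C(CC/C(C)=C/C(=O)OC(C)(C)C)[C@@]2(C)CC[C@@H](OC(=O)CC(C)C)[C@](C)(COC(=O)CC(C)C)[C@@H]2[C@H](O)C1 | intermediate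
33 | (13E)-6β-hydroxy-3α,19-bis(3-methylbutanoyloxy)labda-8,13-dien-15-oic acid (CNP0333611.1; 3R,4S,5R,6R,10S) | CC1=C(CC/C(C)=C/C(=O)O)[C@@]2(C)CC[C@@H](OC(=O)CC(C)C)[C@](C)(COC(=O)CC(C)C)[C@@H]2[C@H](O)C1 | target

**Count and risks**

Total step count: 21. Longest linear sequence: 21 steps (1 → 33); compounds 3, 9, 22, 27 and 31 enter as purchased reagents.

Steps most likely to fail:

1. Step 8. The C5 dienolate may fail to add to the fully substituted C10 beside quaternary C4 (deprotonation of the propenyl methyl, proton transfer or oligomerisation instead), or the ring A chair may discriminate the two enoate faces only weakly. Fallback, from 11 back to 15: soft enolisation with TBSOTf and Et3N (CH2Cl2, −78 → 0 °C) would give the neutral 2-silyloxy triene, TBS dienol ether F1. Heating this in toluene at about 180 °C (sealed, trace Et3N) should close both rings in a concerted intramolecular Diels–Alder reaction through the same endo-ester, exo-tether arrangement to the bicyclic TBS enol ether F2. Brief dilute aqueous acid in THF would hydrolyse only the enol ether and return 15.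

2. Step 10. The extended enolate may be protonated at C9 rather than C7, or the alkene may drift back into conjugation with the C6 ketone during work-up. Fallback, from 17 back to 20: Luche reduction (NaBH4, CeCl3·7H2O, MeOH, −40 °C) from the α face would give the allylic alcohol, 6β-hydroxy-7-ene ester F3. With the ketone gone the ester is the only acceptor, and NaOMe in MeOH should move the β,γ alkene into conjugation at C8–C9 under thermodynamic control to give the 8-ene ester F4. Reduction with i-Bu2AlH then rejoins the route at 20.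

3. Step 19. The hindered, β,γ-unsaturated C6 carbonyl may be enolised by the bulky borohydride instead of reduced, so that conjugated enone appears on work-up; step 20 then also has to tell two free secondary hydroxyls apart. Fallback, from 29 back to 32: one equivalent of LiBH(s-Bu)3 at −78 °C should reduce only the more accessible C3 carbonyl to the 3α-hydroxy 6-ketone F5. Acylation with 31 and DMAP would give the bis-isovalerate 6-ketone F6 with no competing hydroxyl. The small, non-basic NaBH4–CeCl3·7H2O system then reduces C6 from the α face to give 32.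

Further compounds

F1 | step 8 | methyl (2E,6S,7S,8Z,10E)-6,9-bis(TBSO)-7-[(TBSO)methyl]-3,7-dimethyldodeca-2,8,10-trienoate (TBS dienol ether of 11) | C/C=C/C(O[Si](C)(C)C(C)(C)C)=C/[C@@](C)(CO[Si](C)(C)C(C)(C)C)[C@@H](O[Si](C)(C)C(C)(C)C)CC/C(C)=C/C(=O)OC
F2 | step 8 | methyl 3β,6,19-tris(TBSO)-12,13,14,15,16-pentanorlabd-6-en-11-oate (TBS enol ether of 15) | C[C@@H]1[C@H](C(=O)OC)[C@@]2(C)CC[C@H](O[Si](C)(C)C(C)(C)C)[C@](C)(CO[Si](C)(C)C(C)(C)C)[C@@H]2C(O[Si](C)(C)C(C)(C)C)=C1
F3 | step 10 | methyl 3β,19-bis(TBSO)-6β-hydroxy-12,13,14,15,16-pentanorlabd-7-en-11-oate | CC1=C[C@@H](O)[C@H]2[C@@](C)(CO[Si](C)(C)C(C)(C)C)[C@@H](O[Si](C)(C)C(C)(C)C)CC[C@]2(C)[C@H]1C(=O)OC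
F4 | step 10 | methyl 3β,19-bis(TBSO)-6β-hydroxy-12,13,14,15,16-pentanorlabd-8-en-11-oate | CC1=C(C(=O)OC)[C@@]2(C)CC[C@H](O[Si](C)(C)C(C)(C)C)[C@](C)(CO[Si](C)(C)C(C)(C)C)[C@@H]2[C@H](O)C1
F5 | step 19 | tert-butyl (13E)-3α-hydroxy-19-(3-methylbutanoyloxy)-6-oxolabda-8,13-dien-15-oate | CC1=C(CC/C(C)=C/C(=O)OC(C)(C)C)[C@@]2(C)CC[C@@H](O)[C@](C)(COC(=O)CC(C)C)[C@@H]2C(=O)C1
F6 | step 19 | tert-butyl (13E)-3α,19-bis(3-methylbutanoyloxy)-6-oxolabda-8,13-dien-15-oate | CC1=C(CC/C(C)=C/C(=O)OC(C)(C)C)[C@@]2(C)CC[C@@H](OC(=O)CC(C)C)[C@](C)(COC(=O)CC(C)C)[C@@H]2C(=O)C1
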